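Atom labels used throughout: arene C1–C6 (C1 bears C8, C2 bears the isobutyrate oxygen O2, C4 bears C7); C7 = benzylic CH2; C8 = quaternary oxirane carbon; C9 = oxirane CH2; C10 = CH2 of the acetoxymethyl arm; O8 = oxirane oxygen; O10 = alkyl oxygen of the acetate.

## Analysis of the target

The target 12 is a benzene ring with three substituents: at C1 the quaternary carbon C8 of a 2,2-disubstituted oxirane (C8, C9, O8), at C2 an aryl isobutyrate, and at C4 a CH2 group (C7) carrying a pentanoate; C8 also bears the acetoxymethyl arm C10–O10. C8 is the only stereocentre, quaternary and benzylic, with S configuration. It is stereogenic solely because its two oxygenated methylene arms differ: C9 is tied to O8 in the three-membered ring, C10 carries the acetylated O10. The five atoms C8, C9, C10, O8 and O10 are those of an oxetan-3-ol: if the bond of C9 is moved from O8 to O10, a 3-aryl-oxetan-3-ol results that has a mirror plane through C1, C8, O8 and O10 and is achiral. The sensitive groups are the benzylic oxirane (acid opens it at C8 or triggers a Meinwald rearrangement) and three different esters on three different oxygens, of which the aryl ester is an activated acyl donor placed ortho to C8. Any oxygen nucleophile at O8 or O10 can therefore take the isobutyryl group through a six- or seven-membered shift, and a free phenol O2 would attack C9 to give a 2,3-dihydrobenzofuran-3-ol. The synthesis is hard because the quaternary centre must be made enantioselectively, three different acyl groups must be placed without protecting-group traffic, and no hydride, organometal or nucleophilic base may be used once the esters are on.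

## Retrosynthetic reasoning

12 ⇒ 11. The oxirane is cut at O8–C9, not at C8–O8. C8 then keeps all four substituents through the last step, and the acid-labile oxirane appears only in the final operation. Forward, O8 of bromohydrin 11 must displace bromide at C9 (3-exo-tet) under a carbonate base, faster than the neighbouring aryl ester can hand over its acyl group.

11 ⇒ 10. The acetyl group is taken off O10. In 10, O10–H is the only primary hydroxyl and O8–H is tertiary, so the forward acetylation needs no protecting group.

10 ⇒ 9 ⇒ 8 (key disconnection). In 10, C9 carries bromine and C10 carries O10–H. Joining C9 to O10 with loss of HBr gives the oxetane of 8, which is achiral: its two ring CH2 groups are enantiotopic. The cut is made here because the stereocentre then arises from a choice between two identical groups, with no bond made or broken at C8. The same event also decides which arm becomes the electrophile for the oxirane (C9) and which carries the acetate (C10). Forward, a chiral hydrogen-bond donor must steer a silyl bromide to open one CH2–O bond only, giving the bis-silyl ether 9, without touching the three esters.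

8 ⇒ 7 ⇒ 6 ⇒ 5. The silyl cap on O8, the isobutyryl group on O2 and the pentanoyl group on the C7 oxygen are removed in turn. Forward, each acyl group goes onto the only hydroxyl of its kind: a lipase acylates the single primary alcohol of 5 to give 6, an acyl chloride then takes the phenol (7), and silicon caps the tertiary O8–H (8).

5 ⇒ 4 + 3. The C1–C8 bond is cut to the aryllithium 4 and oxetan-3-one 3. This is the only carbon–carbon bond the route forms, and it is formed before any ester is present, so the organometal meets nothing it can attack.

4 ⇒ 2 ⇒ 1. The trilithiated arene 4 comes from bromophenol 2 by deprotonation and bromine–lithium exchange, and 2 from the commercial acid 1 by reduction of the carboxyl group to C7.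

## Alternatives that were turned down

Alternative 1: the textbook route. Both C–O bonds of the oxirane are cut back to the C8=C9 double bond of [4-(3-hydroxyprop-1-en-2-yl)-3-(2-methylpropanoyloxy)phenyl]methyl pentanoate A1. The forward key step is a Sharpless asymmetric epoxidation (Ti(OiPr)4, diethyl tartrate, t-BuOOH) to the epoxy alcohol A2, followed by acetylation. It is about one step shorter, but it was turned down for these reasons:
- The stereocentre would be created by face selection on a 1,1-disubstituted alkene whose aryl group is twisted out of plane by the ortho ester.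
- A2 is a benzylic, tertiary epoxy alcohol held on a Lewis-acidic titanium alkoxide, the situation in which such epoxides open.
- Ti(OiPr)4 is a transesterification catalyst and the aryl isobutyrate is an activated ester.
- A1 needs a cross-coupling with a 2-metallated allyl alcohol that is not a stock item.

Alternative 2: the C8–C9 and O8–C9 bonds are cut, leading to the ketone [4-(2-acetoxyacetyl)-3-(2-methylpropanoyloxy)phenyl]methyl pentanoate A3. The forward key step is a catalytic asymmetric Corey–Chaykovsky methylene transfer (dimethylsulfoxonium methylide, LaLi3(binaphthoxide)3). It was turned down for these reasons: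
- The catalyst class distinguishes aryl from methyl, whereas here it would have to tell a twisted aryl group from CH2OAc.
- The ylide is basic enough to enolise the α-acetoxy ketone and nucleophilic enough to attack the aryl ester.
- The betaine alkoxide at O8 sits next to the ortho ester with a poorer leaving group at C9 than bromide, so acyl shift is favoured over closure.
- A3 itself costs an aryl ketone synthesis plus an α-oxygenation.

Alternative 3: the same hidden symmetry is used in open-chain form. The triol [3-(2-methylpropanoyloxy)-4-(1,2,3-trihydroxypropan-2-yl)phenyl]methyl pentanoate A4 is mono-acetylated with desymmetrisation (lipase and vinyl acetate, or CuCl2 with a chiral bisoxazoline and an acyl chloride) to A5, then the second primary hydroxyl is activated and the oxirane closed. It was turned down for these reasons: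
- A5 is a 1-monoacyl glycerol, and its acetyl group can migrate between the two primary oxygens (directly or via O8), which racemises the very compound that holds the stereo information. A carbon–bromine bond cannot migrate.
- A4 has three free hydroxyls next to the aryl ester.
- A lipase would meet three esters in the substrate.
- The triol needs an enolisable protected dihydroxyacetone for the aryl addition and an extra acidic deprotection, one step more than the oxetane route.

Key step: step 5

Assumption: the sense of enantiotopic-group selection by the squaramide cannot be predicted with certainty for a 3-aryl-3-silyloxyoxetane. The route is written for the catalyst antipode that gives (R)-10; the first run shows which one that is.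

## Route

Step 1
Reactants: 1 4-bromo-3-hydroxybenzoic acid
Product: 2 2-bromo-5-(hydroxymethyl)phenol
Conditions: BH3·THF (3 equiv), THF, 0 → 50 °C; then H2O
Reagents that add atoms: none
Why: Borane reduction of a carboxylic acid to the primary alcohol; the phenol only forms a borate that is hydrolysed on work-up, and the aryl bromide is inert to borane.

Step 2
Reactants: 2 2-bromo-5-(hydroxymethyl)phenol; 3 oxetan-3-one
Product: 5 2-(3-hydroxyoxetan-3-yl)-5-(hydroxymethyl)phenol, via trilithiated arene 4 (not isolated)
Conditions: n-BuLi (2.05 equiv), THF, −78 °C; t-BuLi (2.1 equiv), −78 °C; then 3 (1.3 equiv), −78 → 0 °C; aq. NH4Cl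
Reagents that add atoms: none
Why: Bromine–lithium exchange on the dilithium salt followed by 1,2-addition of the aryllithium to the strained, weakly enolisable ketone, the standard entry to 3-aryl-oxetan-3-ols; both acidic protons are removed first so no protecting group is needed, and the neutral quench avoids acid, under which the ortho phenol could open the oxetane.

Step 3
Reactants: 5 2-(3-hydroxyoxetan-3-yl)-5-(hydroxymethyl)phenol
Product: 6 [3-hydroxy-4-(3-hydroxyoxetan-3-yl)phenyl]methyl pentanoate
Conditions: vinyl pentanoate (3 equiv), immobilised Candida antarctica lipase B, 2-methyltetrahydrofuran, 35 °C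
Reagents that add atoms: vinyl pentanoate, CCCCC(=O)OC=C
Why: Lipase-catalysed irreversible transesterification with a vinyl ester; the enzyme acylates the primary benzylic alcohol but neither the phenol nor the tertiary alcohol, and the neutral medium leaves the oxetane untouched.

Step 4
Reactants: 6 [3-hydroxy-4-(3-hydroxyoxetan-3-yl)phenyl]methyl pentanoate
Product: 8 [3-(2-methylpropanoyloxy)-4-[3-(trimethylsilyloxy)oxetan-3-yl]phenyl]methyl pentanoate, via aryl isobutyrate 7 (not isolated)
Conditions: i-PrCOCl (1.1 equiv), pyridine (3 equiv), CH2Cl2, 0 °C; then Me3SiCl (1.5 equiv), imidazole (3 equiv), 0 °C → rt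
Reagents that add atoms: 2-methylpropanoyl chloride, CC(C)C(Cl)=O; chlorotrimethylsilane, C[Si](C)(C)Cl
Why: Pyridine-mediated O-acylation takes the phenol and not the tertiary alcohol, which needs a stronger acyl-transfer catalyst; silylation in the same flask then caps O8, which removes the acyl acceptor next to the aryl ester and prevents HBr release in step 5.

Step 5
Reactants: 8 [3-(2-methylpropanoyloxy)-4-[3-(trimethylsilyloxy)oxetan-3-yl]phenyl]methyl pentanoate
Product: 10 [4-[(2R)-1-bromo-2,3-dihydroxypropan-2-yl]-3-(2-methylpropanoyloxy)phenyl]methyl pentanoate, via bis(trimethylsilyl) ether 9 (not isolated)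
Conditions: Me3SiBr (1.05 equiv), chiral squaramide 3-{[3,5-bis(trifluoromethyl)phenyl]amino}-4-({3,3-dimethyl-1-oxo-1-[2-(phenanthren-9-yl)pyrrolidin-1-yl]butan-2-yl}amino)cyclobut-3-ene-1,2-dione (5 mol %; the unlike diastereomer, with the enantiomer chosen for (R)-10), t-BuOMe, −80 → −40 °C; then MeOH, pyridinium p-toluenesulfonate (0.1 equiv), 0 °C
Reagents that add atoms: bromotrimethylsilane, C[Si](C)(C)Br
Why: Desymmetrising ring opening of an oxetane under hydrogen-bond-donor (anion-abstraction) catalysis, a known reaction type for 3-substituted and 3,3-disubstituted oxetanes with bromotrimethylsilane. The squaramide binds the bromide of the silyl bromide, silicon is transferred to the ring oxygen O10, and the O-silyloxetanium ion stays paired with the catalyst-bound bromide. Bromide is then delivered in an SN2 step to one of the two enantiotopic ring methylenes, so that the C9–O10 bond breaks, C9 receives bromine and O10 stays on C10 as a silyl ether; no ring is closed here, the four-membered ring is opened and the three-membered ring closes in step 7 by 3-exo-tet attack at the same C9. C8 is not touched: it becomes stereogenic only because its two CH2 arms are made different, so the controlling element is the catalyst alone, and no later step makes or breaks a bond at C8. The selectivity needed is enantiotopic-group selectivity, for which the catalyst must tell the twisted, ortho-substituted aryl group from the OSiMe3 group on C8 (the arylpyrrolidine can stack on the aryl face of the ion pair). Chemoselectivity comes from the substrate: the silyl cap on O8 prevents HBr formation and thus racemic background opening, the aryl ring is not donor-activated so C8 does not ionise, and at −80 °C the three esters do not react with the silyl bromide. Acid-catalysed methanolysis of both silyl ethers then gives the bromo diol without base, so neither oxirane closure nor acyl shift can start before the acetate is in place.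

Step 6
Reactants: 10 [4-[(2R)-1-bromo-2,3-dihydroxypropan-2-yl]-3-(2-methylpropanoyloxy)phenyl]methyl pentanoate
Product: 11 [4-[(2R)-1-acetoxy-3-bromo-2-hydroxypropan-2-yl]-3-(2-methylpropanoyloxy)phenyl]methyl pentanoate
Conditions: Ac2O (1.2 equiv), pyridine, CH2Cl2, 0 °C
Reagents that add atoms: acetic anhydride, CC(=O)OC(C)=O
Why: Chemoselective acetylation of the only primary hydroxyl (O10–H); the tertiary O8–H does not react without an acyl-transfer catalyst, and pyridine is too weak a base to start closure of the bromohydrin.

Step 7
Reactants: 11 [4-[(2R)-1-acetoxy-3-bromo-2-hydroxypropan-2-yl]-3-(2-methylpropanoyloxy)phenyl]methyl pentanoate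
Product: 12 [4-[(2S)-2-(acetoxymethyl)oxiran-2-yl]-3-(2-methylpropanoyloxy)phenyl]methyl pentanoate
Conditions: Cs2CO3 (1.5 equiv), MeCN, 0 °C → rt
Reagents that add atoms: none
Why: Intramolecular Williamson etherification (3-exo-tet) of a bromohydrin, as in the base closure of 3-halo-2-hydroxypropyl esters to glycidyl esters, where ring closure outruns acyl migration; the bromide leaving group and the gem-disubstituted tertiary alkoxide should favour closure further. The geometry at C8 is retained, and the descriptor changes from R to S only because C9 loses bromine and drops below C10 in priority.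

## Compound list

1 | 4-bromo-3-hydroxybenzoic acid | OC(=O)c1ccc(Br)c(O)c1 | starting material
2 | 2-bromo-5-(hydroxymethyl)phenol | OCc1ccc(Br)c(O)c1 | intermediate
3 | oxetan-3-one | O=C1COC1 | starting material
4 | lithium 2-lithio-5-[(lithiooxy)methyl]phenolate (trilithiated arene) | [Li]OCc1ccc([Li])c(O[Li])c1 | intermediate (not isolated)
5 | 2-(3-hydroxyoxetan-3-yl)-5-(hydroxymethyl)phenol | OCc1ccc(C2(O)COC2)c(O)c1 | intermediate
6 | [3-hydroxy-4-(3-hydroxyoxetan-3-yl)phenyl]methyl pentanoate | CCCCC(=O)OCc1ccc(C2(O)COC2)c(O)c1 | intermediate
7 | [4-(3-hydroxyoxetan-3-yl)-3-(2-methylpropanoyloxy)phenyl]methyl pentanoate | CCCCC(=O)OCc1ccc(C2(O)COC2)c(OC(=O)C(C)C)c1 | intermediate (not isolated)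
8 | [3-(2-methylpropanoyloxy)-4-[3-(trimethylsilyloxy)oxetan-3-yl]phenyl]methyl pentanoate | CCCCC(=O)OCc1ccc(C2(O[Si](C)(C)C)COC2)c(OC(=O)C(C)C)c1 | intermediate
9 | [4-[(2R)-1-bromo-2,3-bis(trimethylsilyloxy)propan-2-yl]-3-(2-methylpropanoyloxy)phenyl]methyl pentanoate | CCCCC(=O)OCc1ccc([C@@](O[Si](C)(C)C)(CO[Si](C)(C)C)CBr)c(OC(=O)C(C)C)c1 | intermediate (not isolated)
10 | [4-[(2R)-1-bromo-2,3-dihydroxypropan-2-yl]-3-(2-methylpropanoyloxy)phenyl]methyl pentanoate | CCCCC(=O)OCc1ccc([C@@](O)(CO)CBr)c(OC(=O)C(C)C)c1 | intermediate
11 | [4-[(2R)-1-acetoxy-3-bromo-2-hydroxypropan-2-yl]-3-(2-methylpropanoyloxy)phenyl]methyl pentanoate | CCCCC(=O)OCc1ccc([C@@](O)(COC(C)=O)CBr)c(OC(=O)C(C)C)c1 | intermediate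
12 | [4-[(2S)-2-(acetoxymethyl)oxiran-2-yl]-3-(2-methylpropanoyloxy)phenyl]methyl pentanoate (CNP0107520.1) | CCCCC(=O)OCc1ccc([C@@]2(COC(C)=O)CO2)c(OC(=O)C(C)C)c1 | target

## Step count and risks

Total step count: 7. Longest linear sequence: 7 steps (1 → 12); oxetan-3-one 3 enters in step 2.

**Step 5 (key step).** The most likely failure is poor discrimination between the two enantiotopic CH2 groups, because the catalyst has to tell an ortho-substituted aryl group from a silyloxy group on C8. A second failure mode is racemic background opening if any HBr forms from adventitious water. The 3,3-disubstituted oxetane is also hindered, so opening may be slow at the temperature that gives good selectivity.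

Fallback: asymmetric catalysis is replaced by a resolution. The fallback sets out from 8 and comes back at 11. 8 is opened with Me3SiBr alone (CH2Cl2, −20 °C) to racemic [4-[1-bromo-2,3-bis(trimethylsilyloxy)propan-2-yl]-3-(2-methylpropanoyloxy)phenyl]methyl pentanoate F1 (not isolated). Methanolysis as in step 5 gives racemic [4-(1-bromo-2,3-dihydroxypropan-2-yl)-3-(2-methylpropanoyloxy)phenyl]methyl pentanoate F2. The acetylation of step 6 is then run as a lipase-catalysed kinetic resolution (Burkholderia cepacia lipase, vinyl acetate, t-BuOMe, 30 °C). On the assumption that the (R)-alcohol reacts faster, this should give 11 directly and leave [4-[(2S)-1-bromo-2,3-dihydroxypropan-2-yl]-3-(2-methylpropanoyloxy)phenyl]methyl pentanoate F3, which is removed by chromatography. If the enzyme prefers the other enantiomer, the recovered alcohol is 10 and enters step 6 unchanged.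

**Step 7.** The C8 alkoxide may attack the ortho aryl ester through a six-membered transition state instead of displacing bromide. The phenoxide set free would then close onto C9 (5-exo-tet) to a dihydrobenzofuran. A slower side path is acetyl shift from O10 to O8 followed by 4-exo closure back to an oxetane. Closure is expected to win, but the margin is not known.

Fallback: the order of oxirane closure and phenol acylation is inverted, so that no acyl donor sits next to the alkoxide. The fallback sets out from 11 and comes back at 12.
- The aryl ester alone is cleaved with hydrazinium acetate (DMF, 0 °C) to [4-[(2R)-1-acetoxy-3-bromo-2-hydroxypropan-2-yl]-3-hydroxyphenyl]methyl pentanoate F4.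
- The phenol is silylated at once (i-Pr3SiCl, imidazole, DMF, 0 °C) to [4-[(2R)-1-acetoxy-3-bromo-2-hydroxypropan-2-yl]-3-{[tri(propan-2-yl)silyl]oxy}phenyl]methyl pentanoate F5.
- Cs2CO3 in MeCN closes the oxirane to [4-[(2S)-2-(acetoxymethyl)oxiran-2-yl]-3-{[tri(propan-2-yl)silyl]oxy}phenyl]methyl pentanoate F6.
- The silyl ether is exchanged for the ester in one flask with Bu4NF in the presence of excess 2-methylpropanoic anhydride (THF, −40 °C), so that the phenoxide is acylated as it forms; this gives 12.

**Step 2.** The dilithium salt of 2 may aggregate or precipitate, leaving the exchange incomplete. The aryllithium can also be quenched by proton transfer from the ketone instead of adding to it.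

Fallback: both hydroxyls are masked so that a soluble mono-lithium species adds. The fallback sets out from 2 and comes back at 5. 2 is silylated (i-Pr3SiCl, 2.2 equiv, imidazole, DMF) to [2-bromo-5-({[tri(propan-2-yl)silyl]oxy}methyl)phenoxy]tri(propan-2-yl)silane F7. Exchange with t-BuLi (2 equiv, THF, −78 °C) gives {2-{[tri(propan-2-yl)silyl]oxy}-4-({[tri(propan-2-yl)silyl]oxy}methyl)phenyl}lithium F8 (not isolated); the bulky silyl group and the low temperature hold back silyl migration from oxygen to carbon. Addition to 3 gives 3-[2-{[tri(propan-2-yl)silyl]oxy}-4-({[tri(propan-2-yl)silyl]oxy}methyl)phenyl]oxetan-3-ol F9, and Bu4NF (THF, 0 °C) removes both silyl groups to give 5.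

## Further compounds

F1 | step 5 | racemic [4-[1-bromo-2,3-bis(trimethylsilyloxy)propan-2-yl]-3-(2-methylpropanoyloxy)phenyl]methyl pentanoate | CCCCC(=O)OCc1ccc(C(O[Si](C)(C)C)(CO[Si](C)(C)C)CBr)c(OC(=O)C(C)C)c1
F2 | step 5 | racemic [4-(1-bromo-2,3-dihydroxypropan-2-yl)-3-(2-methylpropanoyloxy)phenyl]methyl pentanoate | CCCCC(=O)OCc1ccc(C(O)(CO)CBr)c(OC(=O)C(C)C)c1
F3 | step 5 | [4-[(2S)-1-bromo-2,3-dihydroxypropan-2-yl]-3-(2-methylpropanoyloxy)phenyl]methyl pentanoate | CCCCC(=O)OCc1ccc([C@](O)(CO)CBr)c(OC(=O)C(C)C)c1
F4 | step 7 | [4-[(2R)-1-acetoxy-3-bromo-2-hydroxypropan-2-yl]-3-hydroxyphenyl]methyl pentanoate | CCCCC(=O)OCc1ccc([C@@](O)(COC(C)=O)CBr)c(O)c1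
F5 | step 7 | [4-[(2R)-1-acetoxy-3-bromo-2-hydroxypropan-2-yl]-3-{[tri(propan-2-yl)silyl]oxy}phenyl]methyl pentanoate | CCCCC(=O)OCc1ccc([C@@](O)(COC(C)=O)CBr)c(O[Si](C(C)C)(C(C)C)C(C)C)c1
F6 | step 7 | [4-[(2S)-2-(acetoxymethyl)oxiran-2-yl]-3-{[tri(propan-2-yl)silyl]oxy}phenyl]methyl pentanoate | CCCCC(=O)OCc1ccc([C@@]2(COC(C)=O)CO2)c(O[Si](C(C)C)(C(C)C)C(C)C)c1
F7 | step 2 | [2-bromo-5-({[tri(propan-2-yl)silyl]oxy}methyl)phenoxy]tri(propan-2-yl)silane | CC(C)[Si](C(C)C)(C(C)C)OCc1ccc(Br)c(O[Si](C(C)C)(C(C)C)C(C)C)c1
F8 | step 2 | {2-{[tri(propan-2-yl)silyl]oxy}-4-({[tri(propan-2-yl)silyl]oxy}methyl)phenyl}lithium | CC(C)[Si](C(C)C)(C(C)C)OCc1ccc([Li])c(O[Si](C(C)C)(C(C)C)C(C)C)c1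
F9 | step 2 | 3-[2-{[tri(propan-2-yl)silyl]oxy}-4-({[tri(propan-2-yl)silyl]oxy}methyl)phenyl]oxetan-3-ol | CC(C)[Si](C(C)C)(C(C)C)OCc1ccc(C2(O)COC2)c(O[Si](C(C)C)(C(C)C)C(C)C)c1
A1 | alternative 1 | [4-(3-hydroxyprop-1-en-2-yl)-3-(2-methylpropanoyloxy)phenyl]methyl pentanoate | CCCCC(=O)OCc1ccc(C(=C)CO)c(OC(=O)C(C)C)c1
A2 | alternative 1 | [4-[(2R)-2-(hydroxymethyl)oxiran-2-yl]-3-(2-methylpropanoyloxy)phenyl]methyl pentanoate | CCCCC(=O)OCc1ccc([C@@]2(CO)CO2)c(OC(=O)C(C)C)c1
A3 | alternative 2 | [4-(2-acetoxyacetyl)-3-(2-methylpropanoyloxy)phenyl]methyl pentanoate | CCCCC(=O)OCc1ccc(C(=O)COC(C)=O)c(OC(=O)C(C)C)c1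
A4 | alternative 3 | [3-(2-methylpropanoyloxy)-4-(1,2,3-trihydroxypropan-2-yl)phenyl]methyl pentanoate | CCCCC(=O)OCc1ccc(C(O)(CO)CO)c(OC(=O)C(C)C)c1
A5 | alternative 3 | [4-[(2S)-1-acetoxy-2,3-dihydroxypropan-2-yl]-3-(2-methylpropanoyloxy)phenyl]methyl pentanoate | CCCCC(=O)OCc1ccc([C@@](O)(COC(C)=O)CO)c(OC(=O)C(C)C)c1
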